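**Plan**

- Retrosynthesis (isochromene numbering throughout): ring B is opened at O2–C3 and C4–C4a, giving a ring A 2,3-dichloroenone (C1 silyl ether, C7/C8 acetonide) and the dienyl methyl ketone of the side chain. Ring A is cut at C4a–C5 (Dieckmann) and traced to a δ-lactone closed by metathesis at C7=C8; the side chain is cut at its two C=C bonds.
- Forward: temporary δ-lactone → cis-diol acetonide → lactone opened with MeLi → ring A by Dieckmann closure → chlorides at C5 and C4a → side chain joined and ring B closed in one pot → global deprotection.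
- Stereochemistry: C8a from an Evans alkylation; C7 and C8 from OsO4 adding anti to the C8a substituent on the lactone, which becomes the all-cis array once ring A is closed through C4a. C5′/C6′ come from ethyl (S)-3-hydroxybutanoate by anti-selective Fráter–Seebach methylation; both side-chain alkenes are E from stabilised ylides.
- Enabling feature: ring B (O2–C1–C8a–C4a–C4–C3) is the internal enol ether of the C1 hydroxyl with a vinylogous 1,3-diketone (C3=O, C4H2, C4a=C5–C6=O). C3 and C4 can therefore arrive as the carbonyl and methyl of a side-chain methyl ketone, and C4a as a vinylogous acyl chloride.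

Key step: step 21

Remark: 15 is drawn as the open hydroxy ketone (it equilibrates with its six-membered hemiketal) and 22 as one enol tautomer.

**Fragment 1 (ring A)**

Step 1
Reactants: 1 (R)-4-benzyl-1,3-oxazolidin-2-one; 2 (E)-but-2-enoyl chloride
Product: 4 (R)-4-benzyl-3-[(E)-but-2-enoyl]-1,3-oxazolidin-2-one, via lithium oxazolidinide 3 (not isolated)
Conditions: n-BuLi, THF, −78 °C; then 2, −78 → 0 °C
Reagents that add atoms: none
Why: N-acylation of the lithiated oxazolidinone with an acid chloride is the standard way to load the Evans auxiliary, and no stereocentre is formed.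

Step 2
Reactants: 4 (R)-4-benzyl-3-[(E)-but-2-enoyl]-1,3-oxazolidin-2-one; 5 benzyl chloromethyl ether
Product: 7 (4R)-4-benzyl-3-[(2S)-2-[(benzyloxy)methyl]but-3-enoyl]-1,3-oxazolidin-2-one, via sodium dienolate 6 (not isolated)
Conditions: NaN(SiMe3)2, THF, −78 °C; then 5, −78 → −40 °C
Reagents that add atoms: none
Why: In this deconjugative Evans alkylation, γ-deprotonation gives the chelated (Z)-dienolate, which should react at its α-carbon (C8a) on the face away from the benzyl group of the (R)-auxiliary and so set (S) at C8a, the α-vinyl imide being protected against epimerisation by A(1,3) strain.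

Step 3
Reactants: 7 (4R)-4-benzyl-3-[(2S)-2-[(benzyloxy)methyl]but-3-enoyl]-1,3-oxazolidin-2-one
Product: 8 (2R)-2-[(benzyloxy)methyl]but-3-en-1-ol
Conditions: LiBH4, MeOH (1 equiv), THF, 0 °C
Reagents that add atoms: none
Why: Reductive cleavage of the N-acyl oxazolidinone gives the primary alcohol (C1) without touching C8a (the descriptor changes only through the priority rules) and returns the auxiliary.

Step 4
Reactants: 8 (2R)-2-[(benzyloxy)methyl]but-3-en-1-ol; 9 2-methylprop-2-enoyl chloride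
Product: 10 (2S)-2-[(benzyloxy)methyl]but-3-en-1-yl 2-methylprop-2-enoate
Conditions: Et3N, DMAP (5 mol%), CH2Cl2, 0 °C
Reagents that add atoms: none
Why: Acylation of a primary alcohol with an acid chloride under amine/DMAP catalysis installs C6, C7 and the C7 methyl as a methacrylate ester.

Step 5
Reactants: 10 (2S)-2-[(benzyloxy)methyl]but-3-en-1-yl 2-methylprop-2-enoate
Product: 11 (5S)-5-[(benzyloxy)methyl]-3-methyl-5,6-dihydro-2H-pyran-2-one
Conditions: second-generation Grubbs catalyst RuCl2(=CHPh)(H2IMes)(PCy3) (5 mol%), CH2Cl2 (5 mM), 40 °C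
Reagents that add atoms: none
Why: Ring-closing metathesis of a methacrylate with a monosubstituted alkene is a known route to α-methyl-α,β-unsaturated δ-lactones and forms C7=C8 with C6 and C8a necessarily cis.

Step 6
Reactants: 11 (5S)-5-[(benzyloxy)methyl]-3-methyl-5,6-dihydro-2H-pyran-2-one
Product: 12 (3R,4R,5S)-5-[(benzyloxy)methyl]-3,4-dihydroxy-3-methyloxan-2-one
Conditions: K2OsO4·2H2O (2 mol%), NMO, citric acid, t-BuOH–H2O (1:1), rt
Reagents that add atoms: N-methylmorpholine N-oxide, C[N+]1([O-])CCOCC1; water, O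
Why: OsO4/NMO syn-dihydroxylation should deliver both oxygens to the lactone face opposite the allylic benzyloxymethyl group on C8a, setting C7 and C8 as (3R,4R); because that exocyclic group becomes ring atom C4a, the anti relation in the lactone is the all-cis relation of C7–OH, C8–OH and C1 in ring A.

Step 7
Reactants: 12 (3R,4R,5S)-5-[(benzyloxy)methyl]-3,4-dihydroxy-3-methyloxan-2-one
Product: 13 (3aR,7S,7aR)-7-[(benzyloxy)methyl]-2,2,3a-trimethyltetrahydro-4H-[1,3]dioxolo[4,5-c]pyran-4-one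
Conditions: 2,2-dimethoxypropane, TsOH·H2O (5 mol%), acetone, rt
Reagents that add atoms: 2,2-dimethoxypropane, COC(C)(C)OC
Why: Acid-catalysed transketalisation converts the cis-diol into its acetonide, which protects C7–OH and C8–OH and later holds C6 and C8a cis for ring A closure.

Step 8
Reactants: 13 (3aR,7S,7aR)-7-[(benzyloxy)methyl]-2,2,3a-trimethyltetrahydro-4H-[1,3]dioxolo[4,5-c]pyran-4-one
Product: 15 1-{(4R,5R)-5-[(2R)-1-(benzyloxy)-3-hydroxypropan-2-yl]-2,2,4-trimethyl-1,3-dioxolan-4-yl}ethan-1-one, via lithium hemiketal alkoxide 14 (not isolated)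
Conditions: MeLi (1.1 equiv), THF, −78 °C; sat. aq. NH4Cl at −78 °C
Reagents that add atoms: methyllithium, [Li]C
Why: Mono-addition of an organolithium to a lactone stops at the tetrahedral lithium hemiketal, which persists at −78 °C, so work-up should give the methyl ketone (C6 with C5 as its methyl) and free the C1 hydroxyl.

Step 9
Reactants: 15 1-{(4R,5R)-5-[(2R)-1-(benzyloxy)-3-hydroxypropan-2-yl]-2,2,4-trimethyl-1,3-dioxolan-4-yl}ethan-1-one
Product: 16 1-{(4R,5R)-5-[(2S)-1-(benzyloxy)-3-[(triethylsilyl)oxy]propan-2-yl]-2,2,4-trimethyl-1,3-dioxolan-4-yl}ethan-1-one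
Conditions: TESCl, imidazole, DMAP (5 mol%), CH2Cl2, 0 °C → rt
Reagents that add atoms: chlorotriethylsilane, CC[Si](Cl)(CC)CC
Why: Silylation of the primary C1 hydroxyl is much faster than that of the hindered tertiary hemiketal hydroxyl, so the ring–chain equilibrium should drain into the open-chain silyl ether.

Step 10
Reactants: 16 1-{(4R,5R)-5-[(2S)-1-(benzyloxy)-3-[(triethylsilyl)oxy]propan-2-yl]-2,2,4-trimethyl-1,3-dioxolan-4-yl}ethan-1-one
Product: 17 1-{(4R,5R)-5-[(2S)-1-hydroxy-3-[(triethylsilyl)oxy]propan-2-yl]-2,2,4-trimethyl-1,3-dioxolan-4-yl}ethan-1-one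
Conditions: H2 (1 atm), Pd/C, EtOAc, rt
Reagents that add atoms: none
Why: Hydrogenolysis of the benzyl ether in a neutral aprotic solvent frees the C4a hydroxyl while the ketone, acetonide and triethylsilyl ether are left alone.

Step 11
Reactants: 17 1-{(4R,5R)-5-[(2S)-1-hydroxy-3-[(triethylsilyl)oxy]propan-2-yl]-2,2,4-trimethyl-1,3-dioxolan-4-yl}ethan-1-one
Product: 18 (2S)-2-[(4R,5R)-5-acetyl-2,2,5-trimethyl-1,3-dioxolan-4-yl]-3-[(triethylsilyl)oxy]propanoic acid
Conditions: TEMPO (7 mol%), NaOCl (2 mol%), NaClO2, MeCN–phosphate buffer (pH 6.7), 35 °C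
Reagents that add atoms: sodium chlorite, [Na+].[O-]Cl=O
Why: TEMPO-catalysed chlorite oxidation takes the primary alcohol through the aldehyde to the acid at near-neutral pH, conditions chosen to spare the silyl ether and the epimerisable C8a centre.

Step 12
Reactants: 18 (2S)-2-[(4R,5R)-5-acetyl-2,2,5-trimethyl-1,3-dioxolan-4-yl]-3-[(triethylsilyl)oxy]propanoic acid
Product: 19 methyl (2S)-2-[(4R,5R)-5-acetyl-2,2,5-trimethyl-1,3-dioxolan-4-yl]-3-[(triethylsilyl)oxy]propanoate
Conditions: TMSCHN2, MeOH–toluene (1:4), 0 °C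
Reagents that add atoms: (trimethylsilyl)diazomethane, C[Si](C)(C)C=[N+]=[N-]
Why: Methylation of the carboxylic acid with (trimethylsilyl)diazomethane is neutral and leaves the ketone and the α-stereocentre untouched.

Step 13
Reactants: 19 methyl (2S)-2-[(4R,5R)-5-acetyl-2,2,5-trimethyl-1,3-dioxolan-4-yl]-3-[(triethylsilyl)oxy]propanoate
Product: 21 (3aR,7S,7aR)-2,2,3a-trimethyl-7-{[(triethylsilyl)oxy]methyl}tetrahydro-1,3-benzodioxole-4,6-dione, via lithium enolate 20 (not isolated)
Conditions: LiN(SiMe3)2 (2.2 equiv), THF, −78 → 0 °C; AcOH quench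
Reagents that add atoms: none
Why: In this Dieckmann-type intramolecular Claisen condensation the base can enolise the ketone only at its methyl group (C7 is fully substituted and the ester α-proton at C8a is less acidic), the enolate acylates at the C4a ester in a 6-exo-trig closure helped by the cis-dioxolane, and the product is held as its dione enolate, which shields C8a.

Step 14
Reactants: 21 (3aR,7S,7aR)-2,2,3a-trimethyl-7-{[(triethylsilyl)oxy]methyl}tetrahydro-1,3-benzodioxole-4,6-dione
Product: 22 (3aR,7S,7aR)-5-chloro-6-hydroxy-2,2,3a-trimethyl-7-{[(triethylsilyl)oxy]methyl}-7,7a-dihydro-1,3-benzodioxol-4(3aH)-one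
Conditions: NCS (1.0 equiv), CH2Cl2, 0 °C
Reagents that add atoms: N-chlorosuccinimide, O=C1CCC(=O)N1Cl
Why: Electrophilic chlorination of an enolised cyclic 1,3-dione occurs at the central carbon (C5), and one equivalent of reagent should limit it to the monochloride.

Step 15
Reactants: 22 (3aR,7S,7aR)-5-chloro-6-hydroxy-2,2,3a-trimethyl-7-{[(triethylsilyl)oxy]methyl}-7,7a-dihydro-1,3-benzodioxol-4(3aH)-one
Product: 23 (3aR,7S,7aR)-5,6-dichloro-2,2,3a-trimethyl-7-{[(triethylsilyl)oxy]methyl}-7,7a-dihydro-1,3-benzodioxol-4(3aH)-one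
Conditions: Ph3PCl2 (1.05 equiv), Et3N, MeCN, 0 °C → rt
Reagents that add atoms: dichlorotriphenylphosphorane, ClP(Cl)(c1ccccc1)(c1ccccc1)c1ccccc1
Why: Chlorodehydration of the enolised dione through an O-phosphonium salt and chloride addition–elimination gives the vinylogous acyl chloride under basic, acid-free conditions, and chloride should enter at C4a because C6 is flanked by the fully substituted C7, as in 4,4-disubstituted cyclohexane-1,3-diones.

**Fragment 2 (side chain)**

Step 16
Reactants: 24 ethyl (3S)-3-hydroxybutanoate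
Product: 26 ethyl (2S,3S)-3-hydroxy-2-methylbutanoate, via dilithium dianion 25 (not isolated)
Conditions: LiN(iPr)2 (2.2 equiv), THF, −78 → −20 °C; MeI, DMPU, −78 → 0 °C
Reagents that add atoms: iodomethane, CI
Why: In the Fráter–Seebach alkylation the chelated dianion of the β-hydroxy ester is methylated on the face opposite the C3 methyl group, giving the anti (2S,3S) product that maps onto C5′/C6′.

Step 17
Reactants: 26 ethyl (2S,3S)-3-hydroxy-2-methylbutanoate
Product: 27 ethyl (2S,3S)-3-[(tert-butyldimethylsilyl)oxy]-2-methylbutanoate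
Conditions: TBSCl, imidazole, DMF, rt
Reagents that add atoms: tert-butylchlorodimethylsilane, CC(C)(C)[Si](C)(C)Cl
Why: Standard silylation of a secondary alcohol gives an ether that survives hydride, ylides, amide base and dilute acid.

Step 18
Reactants: 27 ethyl (2S,3S)-3-[(tert-butyldimethylsilyl)oxy]-2-methylbutanoate
Product: 28 (2S,3S)-3-[(tert-butyldimethylsilyl)oxy]-2-methylbutanal
Conditions: iBu2AlH (1.05 equiv), CH2Cl2, −78 °C; aq. KNaC4H4O6 (potassium sodium tartrate)
Reagents that add atoms: none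
Why: Partial reduction of the ester stops at the aluminium hemiacetal at −78 °C and releases the aldehyde on work-up, and the α-centre should survive if the aldehyde is used at once.

Step 19
Reactants: 28 (2S,3S)-3-[(tert-butyldimethylsilyl)oxy]-2-methylbutanal; 29 2-(triphenyl-λ5-phosphanylidene)propanal
Product: 30 (2E,4R,5S)-5-[(tert-butyldimethylsilyl)oxy]-2,4-dimethylhex-2-enal
Conditions: toluene, 90 °C
Reagents that add atoms: none
Why: Wittig olefination with a stabilised formyl ylide gives the (E)-2-methyl enal under neutral conditions, and the conjugated product is less electrophilic than the starting aldehyde, which limits a second olefination.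

Step 20
Reactants: 30 (2E,4R,5S)-5-[(tert-butyldimethylsilyl)oxy]-2,4-dimethylhex-2-enal; 31 1-(triphenyl-λ5-phosphanylidene)propan-2-one
Product: 32 (3E,5E,7R,8S)-8-[(tert-butyldimethylsilyl)oxy]-5,7-dimethylnona-3,5-dien-2-one
Conditions: toluene, 90 °C
Reagents that add atoms: none
Why: A second Wittig olefination with the stabilised acetyl ylide should give the (E)-enone and completes the dienyl methyl ketone.

**Coupling and end game**

Step 21
Reactants: 32 (3E,5E,7R,8S)-8-[(tert-butyldimethylsilyl)oxy]-5,7-dimethylnona-3,5-dien-2-one; 23 (3aR,7S,7aR)-5,6-dichloro-2,2,3a-trimethyl-7-{[(triethylsilyl)oxy]methyl}-7,7a-dihydro-1,3-benzodioxol-4(3aH)-one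
Product: 36 7,8-O-isopropylidene-6′-O-(tert-butyldimethylsilyl) derivative of the target, via lithium enolate 33 (not isolated), via silyloxy enedione 34 (not isolated), via hydroxy enedione 35 (not isolated)
Conditions: 32 (2.2 equiv), LiN(SiMe3)2 (2.1 equiv), THF, −78 °C; 23 (1.0 equiv), −78 → −30 °C; then 1 M aq. HCl–THF, 0 °C → rt
Reagents that add atoms: none
Why: LiN(SiMe3)2 removes a proton from the acetyl methyl of 32 to give the kinetic cross-conjugated enolate 33, whose carbon adds to C4a of 23, the β-carbon of a vinylogous acyl chloride, and chloride is expelled (C4–C4a bond); the acidic C4 methylene of enedione 34 is then masked as its extended enolate by the second equivalent of 33. The closest known reaction type is addition–elimination of ketone enolates on β-chloro enones, followed by acid cyclodehydration of δ-hydroxy 1,3-dicarbonyl compounds to pyran enol ethers. On acidification the triethylsilyl ether is cleaved, the C1 hydroxyl of 35 attacks the C3 carbonyl in a 6-exo-trig hemiketalisation, and loss of water toward C4 gives the C3=C4 enol ether of ring B (O2–C3 bond), driven by conjugation through C4a=C5 to the C6 carbonyl. No stereocentre is created: C7, C8 and C8a are carried over from 23 and C5′/C6′ from 32. The step needs C-attack at C4a to win over abstraction of the γ-proton at C8a, 1,2-addition at C6 and O-alkylation, which low temperature, the lithium counter-ion, the absence of free amide base (the enolate is preformed with a slight deficit of base) and the shielding of C6 by the fully substituted C7 should secure. The acid must remove only the primary triethylsilyl group, which dilute HCl at 0 °C should do in the presence of the secondary tert-butyldimethylsilyl ether and the acetonide.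

Step 22
Reactants: 36 7,8-O-isopropylidene-6′-O-(tert-butyldimethylsilyl) derivative of the target
Product: 37 (7R,8R,8aS)-5-chloro-7,8-dihydroxy-3-[(1E,3E,5R,6S)-6-hydroxy-3,5-dimethylhepta-1,3-dien-1-yl]-7-methyl-1,7,8,8a-tetrahydro-6H-isochromen-6-one
Conditions: TFA–H2O (9:1), 0 °C → rt
Reagents that add atoms: none
Why: Aqueous trifluoroacetic acid hydrolyses the acetonide and cleaves the secondary silyl ether in one operation, while the push–pull enol ether of ring B is stabilised by conjugation to the C6 carbonyl and no stereocentre is involved.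

**Compound list**

1 | (R)-4-benzyl-1,3-oxazolidin-2-one | O=C1OC[C@@H](Cc2ccccc2)N1 | starting material
2 | (E)-but-2-enoyl chloride | C/C=C/C(Cl)=O | starting material
3 | lithium (R)-4-benzyl-2-oxo-1,3-oxazolidin-3-ide | [Li+].O=C1OC[C@@H](Cc2ccccc2)[N-]1 | intermediate
4 | (R)-4-benzyl-3-[(E)-but-2-enoyl]-1,3-oxazolidin-2-one | C/C=C/C(=O)N1C(=O)OC[C@H]1Cc1ccccc1 | intermediate
5 | benzyl chloromethyl ether | ClCOCc1ccccc1 | starting material
6 | sodium (Z)-dienolate of 4 | [Na+].[O-]/C(=C\C=C)N1C(=O)OC[C@H]1Cc1ccccc1 | intermediate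
7 | (4R)-4-benzyl-3-[(2S)-2-[(benzyloxy)methyl]but-3-enoyl]-1,3-oxazolidin-2-one | C=C[C@@H](COCc1ccccc1)C(=O)N1C(=O)OC[C@H]1Cc1ccccc1 | intermediate
8 | (2R)-2-[(benzyloxy)methyl]but-3-en-1-ol | OC[C@H](COCc1ccccc1)C=C | intermediate
9 | 2-methylprop-2-enoyl chloride | C=C(C)C(Cl)=O | starting material
10 | (2S)-2-[(benzyloxy)methyl]but-3-en-1-yl 2-methylprop-2-enoate | C=C(C)C(=O)OC[C@H](COCc1ccccc1)C=C | intermediate
11 | (5S)-5-[(benzyloxy)methyl]-3-methyl-5,6-dihydro-2H-pyran-2-one | O=C1OC[C@H](COCc2ccccc2)C=C1C | intermediate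
12 | (3R,4R,5S)-5-[(benzyloxy)methyl]-3,4-dihydroxy-3-methyloxan-2-one | O=C1OC[C@H](COCc2ccccc2)[C@@H](O)[C@@]1(C)O | intermediate
13 | (3aR,7S,7aR)-7-[(benzyloxy)methyl]-2,2,3a-trimethyltetrahydro-4H-[1,3]dioxolo[4,5-c]pyran-4-one | O=C1OC[C@H](COCc2ccccc2)[C@H]2OC(C)(C)O[C@@]12C | intermediate
14 | lithium hemiketal alkoxide from MeLi addition to 13 (hemiketal carbon undefined) | [Li]OC1(C)OC[C@H](COCc2ccccc2)[C@H]2OC(C)(C)O[C@@]12C | intermediate
15 | 1-{(4R,5R)-5-[(2R)-1-(benzyloxy)-3-hydroxypropan-2-yl]-2,2,4-trimethyl-1,3-dioxolan-4-yl}ethan-1-one | CC(=O)[C@]1(C)OC(C)(C)O[C@@H]1[C@@H](COCc2ccccc2)CO | intermediate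
16 | 1-{(4R,5R)-5-[(2S)-1-(benzyloxy)-3-[(triethylsilyl)oxy]propan-2-yl]-2,2,4-trimethyl-1,3-dioxolan-4-yl}ethan-1-one | CC(=O)[C@]1(C)OC(C)(C)O[C@@H]1[C@@H](COCc2ccccc2)CO[Si](CC)(CC)CC | intermediate
17 | 1-{(4R,5R)-5-[(2S)-1-hydroxy-3-[(triethylsilyl)oxy]propan-2-yl]-2,2,4-trimethyl-1,3-dioxolan-4-yl}ethan-1-one | CC(=O)[C@]1(C)OC(C)(C)O[C@@H]1[C@@H](CO)CO[Si](CC)(CC)CC | intermediate
18 | (2S)-2-[(4R,5R)-5-acetyl-2,2,5-trimethyl-1,3-dioxolan-4-yl]-3-[(triethylsilyl)oxy]propanoic acid | CC(=O)[C@]1(C)OC(C)(C)O[C@@H]1[C@@H](C(=O)O)CO[Si](CC)(CC)CC | intermediate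
19 | methyl (2S)-2-[(4R,5R)-5-acetyl-2,2,5-trimethyl-1,3-dioxolan-4-yl]-3-[(triethylsilyl)oxy]propanoate | CC(=O)[C@]1(C)OC(C)(C)O[C@@H]1[C@@H](C(=O)OC)CO[Si](CC)(CC)CC | intermediate
20 | lithium enolate of 19 (acetyl methyl deprotonated) | [Li]OC(=C)[C@]1(C)OC(C)(C)O[C@@H]1[C@@H](C(=O)OC)CO[Si](CC)(CC)CC | intermediate
21 | (3aR,7S,7aR)-2,2,3a-trimethyl-7-{[(triethylsilyl)oxy]methyl}tetrahydro-1,3-benzodioxole-4,6-dione | O=C1CC(=O)[C@]2(C)OC(C)(C)O[C@@H]2[C@@H]1CO[Si](CC)(CC)CC | intermediate
22 | (3aR,7S,7aR)-5-chloro-6-hydroxy-2,2,3a-trimethyl-7-{[(triethylsilyl)oxy]methyl}-7,7a-dihydro-1,3-benzodioxol-4(3aH)-one | OC1=C(Cl)C(=O)[C@]2(C)OC(C)(C)O[C@@H]2[C@@H]1CO[Si](CC)(CC)CC | intermediate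
23 | (3aR,7S,7aR)-5,6-dichloro-2,2,3a-trimethyl-7-{[(triethylsilyl)oxy]methyl}-7,7a-dihydro-1,3-benzodioxol-4(3aH)-one (fragment 1) | ClC1=C(Cl)C(=O)[C@]2(C)OC(C)(C)O[C@@H]2[C@@H]1CO[Si](CC)(CC)CC | intermediate
24 | ethyl (3S)-3-hydroxybutanoate | CCOC(=O)C[C@H](C)O | starting material
25 | dilithium dianion of 24 (enolate alkoxide) | [Li]OC(OCC)=C[C@H](C)O[Li] | intermediate
26 | ethyl (2S,3S)-3-hydroxy-2-methylbutanoate | CCOC(=O)[C@@H](C)[C@H](C)O | intermediate
27 | ethyl (2S,3S)-3-[(tert-butyldimethylsilyl)oxy]-2-methylbutanoate | CCOC(=O)[C@@H](C)[C@H](C)O[Si](C)(C)C(C)(C)C | intermediate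
28 | (2S,3S)-3-[(tert-butyldimethylsilyl)oxy]-2-methylbutanal | O=C[C@@H](C)[C@H](C)O[Si](C)(C)C(C)(C)C | intermediate
29 | 2-(triphenyl-λ5-phosphanylidene)propanal | CC(C=O)=P(c1ccccc1)(c1ccccc1)c1ccccc1 | starting material
30 | (2E,4R,5S)-5-[(tert-butyldimethylsilyl)oxy]-2,4-dimethylhex-2-enal | O=C/C(C)=C/[C@@H](C)[C@H](C)O[Si](C)(C)C(C)(C)C | intermediate
31 | 1-(triphenyl-λ5-phosphanylidene)propan-2-one | CC(=O)C=P(c1ccccc1)(c1ccccc1)c1ccccc1 | starting material
32 | (3E,5E,7R,8S)-8-[(tert-butyldimethylsilyl)oxy]-5,7-dimethylnona-3,5-dien-2-one (fragment 2) | CC(=O)/C=C/C(C)=C/[C@@H](C)[C@H](C)O[Si](C)(C)C(C)(C)C | intermediate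
33 | lithium enolate of 32 (acetyl methyl deprotonated) | [Li]OC(=C)/C=C/C(C)=C/[C@@H](C)[C@H](C)O[Si](C)(C)C(C)(C)C | intermediate
34 | (3E,5E,7R,8S)-8-[(tert-butyldimethylsilyl)oxy]-1-[(3aR,7S,7aR)-5-chloro-2,2,3a-trimethyl-4-oxo-7-{[(triethylsilyl)oxy]methyl}-3a,4,7,7a-tetrahydro-1,3-benzodioxol-6-yl]-5,7-dimethylnona-3,5-dien-2-one | CC(/C=C/C(=O)CC1=C(Cl)C(=O)[C@]2(C)OC(C)(C)O[C@@H]2[C@@H]1CO[Si](CC)(CC)CC)=C\[C@@H](C)[C@H](C)O[Si](C)(C)C(C)(C)C | intermediate
35 | the 7-(hydroxymethyl) analogue of 34 (C1 hydroxyl free) | CC(/C=C/C(=O)CC1=C(Cl)C(=O)[C@]2(C)OC(C)(C)O[C@@H]2[C@@H]1CO)=C\[C@@H](C)[C@H](C)O[Si](C)(C)C(C)(C)C | intermediate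
36 | target protected as C7/C8 acetonide and C6′ tert-butyldimethylsilyl ether, ring (7R,8R,8aS), side chain (1′E,3′E,5′R,6′S) | CC(/C=C/C1=CC2=C(Cl)C(=O)[C@]3(C)OC(C)(C)O[C@@H]3[C@@H]2CO1)=C\[C@@H](C)[C@H](C)O[Si](C)(C)C(C)(C)C | intermediate
37 | (7R,8R,8aS)-5-chloro-7,8-dihydroxy-3-[(1E,3E,5R,6S)-6-hydroxy-3,5-dimethylhepta-1,3-dien-1-yl]-7-methyl-1,7,8,8a-tetrahydro-6H-isochromen-6-one | CC(/C=C/C1=CC2=C(Cl)C(=O)[C@](C)(O)[C@H](O)[C@@H]2CO1)=C\[C@@H](C)[C@H](C)O | target

**Step count and risks**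

Total: 22 steps. Longest linear sequence: 17 steps (steps 1–15, 21, 22); the side chain is a 5-step branch (steps 16–20).

Steps most likely to fail:

1. Step 21. Proton abstraction at C8a by the enolate, followed by β-elimination of the C1 silyloxy or C8 alkoxy group, may outrun the vinylic substitution. Proton exchange on warming could also move the enolate of 32 into its extended form and erode C5′. Fallback, setting out from enal 30 and dichloroenone 23 and coming back at 36: a Horner–Wadsworth–Emmons reaction of 30 with diethyl [3-(trimethylsilyl)prop-2-yn-1-yl]phosphonate (LiN(SiMe3)2, THF) should give the silyl dienyne F1, and K2CO3/MeOH the terminal dienyne F2. Sonogashira coupling of F2 at the activated C4a chloride of 23 (PdCl2(PPh3)2, CuI (copper monoiodide), Et3N) forms the C4–C4a bond in the alkynyl chloroenone F3. PPTS/MeOH then frees the C1 hydroxyl to give the hydroxy enynone F4, and 6-endo-dig addition of that hydroxyl to C3 of the enone-activated alkyne (AuCl(PPh3)/AgOTf, or DBU as an oxa-Michael addition) closes ring B and gives 36.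

2. Step 15. O-activation of the chloro dione may not discriminate well enough between the two oxygens, so that chloride also enters at C6, and the phosphorane may attack the primary silyl ether. Fallback, setting out from alcohol 17 and coming back at 23, in which the C6 carbonyl is fixed by construction: Dess–Martin oxidation gives the keto aldehyde F5, and amine-catalysed intramolecular aldol condensation (pyrrolidine, AcOH) closes ring A as the enone F6. Chlorine addition gives the dichloro ketone F7, and Et3N-induced loss of HCl the 2-chloro enone F8. A second chlorine addition gives the trichloro ketone F9, and dehydrochlorination (Li2CO3, LiCl, DMF) removes the C4a proton with a C5 chloride to give 23.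

3. Step 9 (with step 8). The silylating agent may capture the cyclic hemiketal instead of the open chain, or the hemiketal may not open at a useful rate; a second addition of MeLi in step 8 is the related risk. Fallback, setting out from lactone 13 and coming back at 16: aminolysis with MeNH(OMe)·HCl/Me2AlCl opens the lactone to the hydroxy Weinreb amide F10, which cannot close to a hemiketal. TESCl/imidazole gives the silyl ether amide F11, and MeMgBr converts the amide into the methyl ketone 16.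

**Further compounds**

F1 | step 21 | tert-butyl{[(2S,3R,4E,6E)-3,5-dimethyl-9-(trimethylsilyl)nona-4,6-dien-8-yn-2-yl]oxy}dimethylsilane | C[Si](C)(C)C#C/C=C/C(C)=C/[C@@H](C)[C@H](C)O[Si](C)(C)C(C)(C)C
F2 | step 21 | tert-butyl{[(2S,3R,4E,6E)-3,5-dimethylnona-4,6-dien-8-yn-2-yl]oxy}dimethylsilane | C#C/C=C/C(C)=C/[C@@H](C)[C@H](C)O[Si](C)(C)C(C)(C)C
F3 | step 21 | 23 with the C4a chloride replaced by the (3E,5E,7R,8S)-8-[(tert-butyldimethylsilyl)oxy]-5,7-dimethylnona-3,5-dien-1-yn-1-yl group | CC(/C=C/C#CC1=C(Cl)C(=O)[C@]2(C)OC(C)(C)O[C@@H]2[C@@H]1CO[Si](CC)(CC)CC)=C\[C@@H](C)[C@H](C)O[Si](C)(C)C(C)(C)C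
F4 | step 21 | F3 with the C1 hydroxyl free | CC(/C=C/C#CC1=C(Cl)C(=O)[C@]2(C)OC(C)(C)O[C@@H]2[C@@H]1CO)=C\[C@@H](C)[C@H](C)O[Si](C)(C)C(C)(C)C
F5 | step 15 | (2S)-2-[(4R,5R)-5-acetyl-2,2,5-trimethyl-1,3-dioxolan-4-yl]-3-[(triethylsilyl)oxy]propanal | CC(=O)[C@]1(C)OC(C)(C)O[C@@H]1[C@@H](C=O)CO[Si](CC)(CC)CC
F6 | step 15 | (3aR,7S,7aR)-2,2,3a-trimethyl-7-{[(triethylsilyl)oxy]methyl}-7,7a-dihydro-1,3-benzodioxol-4(3aH)-one | C1=CC(=O)[C@]2(C)OC(C)(C)O[C@@H]2[C@@H]1CO[Si](CC)(CC)CC
F7 | step 15 | 5,6-dichloro-5,6-dihydro derivative of F6 (new centres undefined) | ClC1C(Cl)C(=O)[C@]2(C)OC(C)(C)O[C@@H]2[C@@H]1CO[Si](CC)(CC)CC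
F8 | step 15 | (3aR,7S,7aR)-5-chloro-2,2,3a-trimethyl-7-{[(triethylsilyl)oxy]methyl}-7,7a-dihydro-1,3-benzodioxol-4(3aH)-one | C1=C(Cl)C(=O)[C@]2(C)OC(C)(C)O[C@@H]2[C@@H]1CO[Si](CC)(CC)CC
F9 | step 15 | 5,5,6-trichloro-5,6-dihydro derivative of F6 (C6 undefined) | ClC1C(Cl)(Cl)C(=O)[C@]2(C)OC(C)(C)O[C@@H]2[C@@H]1CO[Si](CC)(CC)CC
F10 | step 9 | (4R,5R)-5-[(2R)-1-(benzyloxy)-3-hydroxypropan-2-yl]-N-methoxy-N,2,2,4-tetramethyl-1,3-dioxolane-4-carboxamide | CON(C)C(=O)[C@]1(C)OC(C)(C)O[C@@H]1[C@@H](COCc2ccccc2)CO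
F11 | step 9 | (4R,5R)-5-[(2S)-1-(benzyloxy)-3-[(triethylsilyl)oxy]propan-2-yl]-N-methoxy-N,2,2,4-tetramethyl-1,3-dioxolane-4-carboxamide | CON(C)C(=O)[C@]1(C)OC(C)(C)O[C@@H]1[C@@H](COCc2ccccc2)CO[Si](CC)(CC)CC
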